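**Retrosynthetic overview**
1. Target 13 ⇒ its terminal CH2–OH bond: water adds to the bilane azafulvene 12, which hydroxymethylbilane synthase forms from aminomethylbilane 11; this is done last because 13 is labile.
2. 11 ⇒ bilane lactam 10 (hydrolysis) ⇒ 2+2 head-to-tail union of aminomethyl dipyrromethane 8 (electrophile at its CH2NH2 head) with dipyrromethane lactam 7 (nucleophile at its free α-position, head masked as lactam); 8 comes from 7 by hydrolysis.
3. 7 ⇒ 1+1 union of porphobilinogen 5 (electrophile) with its lactam methyl ester 4 (nucleophile); 5 comes from 4 by hydrolysis.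
4. 4 ⇒ key disconnection at the pyrrole N1–C2 bond (plus the lactam C–N bond): a Knorr-type union of two molecules of methyl 5-aminolevulinate 1.
5. Ring order: pyrrole and fused lactam (step 1), then the same ring joined 1+1 (step 3) and 2+2 (step 5), lactams opened in between; no macrocycle is formed.

Assumption: the target has no stereocentres, so no stereocontrol is needed. Because the free octa-acid cyclises to uroporphyrinogen I within minutes near neutral pH, 13 is delivered as its octapotassium salt in solution at pH ≥ 13; 8 and 11 are handled as cold alkaline stock solutions. All are drawn in the neutral form.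

**Step 1**
Reactants: 1 methyl 5-aminolevulinate hydrochloride (2 equiv)
Product: 4 porphobilinogen lactam methyl ester, via dihydropyrazine diester 2 (not isolated), via porphobilinogen dimethyl ester 3 (not isolated)
Conditions: 5-methoxyanthranilic acid (20 mol %), NaOAc (1.05 equiv), degassed MeOH (0.5 M), 55 °C, Ar, dark, 24 h
Reagents that add atoms: none
Why: Proposed new method: an arylamine-catalysed Knorr-type self-condensation of an α-amino ketone, in which buffered 1 dimerises reversibly through two ketimine C–N bonds to dihydropyrazine 2, the catalyst (ortho-CO2H as proton shuttle) opens one C=N of 2 by transimination so that the surviving ketimine C–N bond (the future pyrrole N1–C2 bond) holds the two units together while the other unit carries an electrophilic N-aryl ketiminium, the side-chain enamine (C3 of the first unit; the competing C5 enamine carbon bears an ammonium group in the acidic buffer and is a far poorer nucleophile) closes the five-membered ring by intramolecular Mannich addition, and β-elimination of the arylamine followed by irreversible aromatisation gives 3, whose aminomethyl group at once acylates on the neighbouring acetate ester to give lactam 4, which cannot self-condense as free porphobilinogen does; the closest known reactions are the Knorr pyrrole synthesis, anthranilate nucleophilic catalysis of imine exchange, primary-amine iminium Mannich catalysis and the two-Schiff-base mechanism of porphobilinogen synthase; no stereocentre is formed.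

**Step 2**
Reactants: 4 porphobilinogen lactam methyl ester
Product: 5 porphobilinogen
Conditions: 2 M KOH (aq), rt, Ar, dark, 72 h; then AcOH to pH 5.5, 0 °C (crystallisation)
Reagents that add atoms: water, O (delivered as aqueous potassium hydroxide, [K+].[OH-])
Why: Saponification of the methyl ester and hydroxide opening of the six-membered lactam is the standard last step of porphobilinogen syntheses; the electron-rich pyrrole is stable in strong base, and isolation at the isoelectric point avoids acid-promoted self-condensation; no stereocentre is formed.

**Step 3**
Reactants: 5 porphobilinogen; 4 porphobilinogen lactam methyl ester (in excess)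
Product: 7 dipyrromethane lactam methyl ester, via porphobilinogen azafulvene 6 (not isolated)
Conditions: 5 (in degassed 0.1 M aq. NaHCO3) added by syringe pump over 8 h to 4 (8 equiv) in degassed MeOH/0.5 M NaOAc–AcOH buffer pH 4.8 (1:1), 60 °C, Ar, dark; excess 4 extracted at pH 8 and recycled, then C18 chromatography
Reagents that add atoms: none
Why: Mannich-base alkylation of an α-free pyrrole (deaminative azafulvene coupling, the classical aminomethylpyrrole route to dipyrromethanes): in warm weakly acidic buffer the aminomethyl group of 5 leaves as ammonium to give azafulvene 6, which is captured at C2 of 4, the only free α-position of a partner whose own CH2–N is locked in the lactam and cannot ionise, while the eight-fold excess of 4 and the slow addition of 5 hold back self-condensation of 5 and a second alkylation of 7; no stereocentre is formed.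

**Step 4**
Reactants: 7 dipyrromethane lactam methyl ester
Product: 8 aminomethyl dipyrromethane tetra-acid
Conditions: 2 M KOH (aq), rt, Ar, dark, 72 h; then AcOH to pH 9, 0 °C (stock solution, used at once)
Reagents that add atoms: water, O (delivered as aqueous potassium hydroxide, [K+].[OH-])
Why: Lactam opening and ester saponification with aqueous hydroxide, the same reaction as step 2; the dipyrromethane is stable to strong base under argon, and 8 is kept cold at pH 9 because, like 5, it self-condenses in acid; no stereocentre is formed.

**Step 5**
Reactants: 8 aminomethyl dipyrromethane tetra-acid; 7 dipyrromethane lactam methyl ester (in excess)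
Product: 10 bilane lactam methyl ester, via dipyrromethane azafulvene 9 (not isolated)
Conditions: 8 (stock solution) added by syringe pump over 8 h to 7 (4 equiv) in degassed MeOH/0.5 M NaOAc–AcOH buffer pH 4.8 (1:1), 50 °C, Ar, dark; DEAE anion exchange (recovers 7), then C18
Reagents that add atoms: none
Why: A second Mannich-base alkylation through azafulvene 9 (same reaction type as step 3, now 2+2): 8 ionises at its aminomethyl head and is captured by the free α-position of the terminal ring of 7, whose head is again masked as the lactam, which fixes the head-to-tail order of all four rings, while the four-fold excess of 7 and the slow addition of 8 suppress the self-coupling of 8 that would lead on to uroporphyrinogen I; no stereocentre is formed.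

**Step 6**
Reactants: 10 bilane lactam methyl ester
Product: 11 aminomethylbilane
Conditions: 2 M KOH (aq), rt, Ar, dark, 72 h; then AcOH to pH 8.5, 0 °C (stock solution, used at once)
Reagents that add atoms: water, O (delivered as aqueous potassium hydroxide, [K+].[OH-])
Why: Lactam opening and ester saponification with aqueous hydroxide is the standard way to release an aminomethylbilane from its lactam ester; 11 is stable at alkaline pH and far more robust than 13, so it can be stored cold until the last step; no stereocentre is formed.

**Step 7**
Reactants: 11 aminomethylbilane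
Product: 13 preuroporphyrinogen (hydroxymethylbilane), via bilane azafulvene 12 (not isolated)
Conditions: His6-hydroxymethylbilane synthase (E. coli HemC, holo-enzyme) immobilised on Ni-NTA agarose, 1 mM 11 in degassed 50 mM Tris·HCl pH 8.2, 15 °C, flow (residence ca. 3 min); effluent directly into ice-cold 2 M KOH (final pH ≥ 13), Ar
Reagents that add atoms: water, O
Why: Enzymatic deaminative hydroxylation (the hydroxymethylbilane synthase reaction run on the preformed bilane): the synthase accepts 11, eliminates ammonia from its aminomethyl terminus to give azafulvene 12 and releases it by addition of water, forming the terminal C–O bond, while the short residence time and the quench to pH ≥ 13, where 13 is stable, outrun spontaneous cyclisation to uroporphyrinogen I; no stereocentre is formed.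

**Compound list**
1 | methyl 5-aminolevulinate hydrochloride (methyl 5-amino-4-oxopentanoate hydrochloride) | COC(=O)CCC(=O)CN.Cl | starting material
2 | dimethyl 3,3'-(3,6-dihydropyrazine-2,5-diyl)dipropanoate (dihydropyrazine diester) | COC(=O)CCC1=NCC(CCC(=O)OC)=NC1 | intermediate
3 | porphobilinogen dimethyl ester (methyl 3-[5-(aminomethyl)-4-(2-methoxy-2-oxoethyl)-1H-pyrrol-3-yl]propanoate) | COC(=O)CCc1c[nH]c(CN)c1CC(=O)OC | intermediate
4 | porphobilinogen lactam methyl ester (methyl 3-(5-oxo-4,5,6,7-tetrahydro-1H-pyrrolo[2,3-c]pyridin-3-yl)propanoate) | COC(=O)CCc1c[nH]c2CNC(=O)Cc12 | intermediate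
5 | porphobilinogen (3-[5-(aminomethyl)-4-(carboxymethyl)-1H-pyrrol-3-yl]propanoic acid) | NCc1[nH]cc(CCC(=O)O)c1CC(=O)O | intermediate
6 | porphobilinogen azafulvene (3-[4-(carboxymethyl)-5-methylidene-5H-pyrrol-3-yl]propanoic acid) | C=C1N=CC(CCC(=O)O)=C1CC(=O)O | intermediate
7 | dipyrromethane lactam methyl ester (3-[4-(carboxymethyl)-5-{[3-(3-methoxy-3-oxopropyl)-5-oxo-4,5,6,7-tetrahydro-1H-pyrrolo[2,3-c]pyridin-2-yl]methyl}-1H-pyrrol-3-yl]propanoic acid) | COC(=O)CCc1c(Cc3[nH]cc(CCC(=O)O)c3CC(=O)O)[nH]c2CNC(=O)Cc12 | intermediate
8 | aminomethyl dipyrromethane tetra-acid (3-[5-(aminomethyl)-2-{[4-(2-carboxyethyl)-3-(carboxymethyl)-1H-pyrrol-2-yl]methyl}-4-(carboxymethyl)-1H-pyrrol-3-yl]propanoic acid; head-to-tail dimer of 5) | NCc1[nH]c(Cc2[nH]cc(CCC(=O)O)c2CC(=O)O)c(CCC(=O)O)c1CC(=O)O | intermediate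
9 | dipyrromethane azafulvene (8 without NH3: aminomethyl ring as 2-methylene-2H-pyrrole, second ring unchanged) | C=C1N=C(Cc2[nH]cc(CCC(=O)O)c2CC(=O)O)C(CCC(=O)O)=C1CC(=O)O | intermediate
10 | bilane lactam methyl ester (rings B, C, D as in 13; ring A as the 5-oxo-4,5,6,7-tetrahydro-1H-pyrrolo[2,3-c]pyridine lactam with the methyl propanoate at C3 and the CH2 bridge to ring B at C2) | O=C(O)CCc1c[nH]c(Cc2[nH]c(Cc3[nH]c(Cc4[nH]c5CNC(=O)Cc5c4CCC(=O)OC)c(CC(=O)O)c3CCC(=O)O)c(CC(=O)O)c2CCC(=O)O)c1CC(=O)O | intermediate
11 | aminomethylbilane (13 with CH2NH2 in place of CH2OH) | O=C(O)CCc1c[nH]c(Cc2[nH]c(Cc3[nH]c(Cc4[nH]c(CN)c(CC(=O)O)c4CCC(=O)O)c(CC(=O)O)c3CCC(=O)O)c(CC(=O)O)c2CCC(=O)O)c1CC(=O)O | intermediate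
12 | bilane azafulvene (ring A of 13 as 2-methylene-2H-pyrrole, other three rings as in 13) | O=C(O)CCc1c[nH]c(Cc2[nH]c(Cc3[nH]c(CC4=NC(=C)C(CC(=O)O)=C4CCC(=O)O)c(CC(=O)O)c3CCC(=O)O)c(CC(=O)O)c2CCC(=O)O)c1CC(=O)O | intermediate
13 | preuroporphyrinogen (hydroxymethylbilane; achiral; kept as octapotassium salt at pH ≥ 13) | O=C(O)CCc1c[nH]c(Cc2[nH]c(Cc3[nH]c(Cc4[nH]c(CO)c(CC(=O)O)c4CCC(=O)O)c(CC(=O)O)c3CCC(=O)O)c(CC(=O)O)c2CCC(=O)O)c1CC(=O)O | target

**Totals**
Total step count: 7. Longest linear sequence: 7 (1 → 4 → 5 → 7 → 8 → 10 → 11 → 13); 4 and 7 are each used a second time as the nucleophilic coupling partner.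

**Steps most likely to fail**

Step 1 (the proposed new method) is the most uncertain. The dihydropyrazine 2 may simply persist or be oxidised to the pyrazine, or ring closure may occur from the wrong enamine. The fallback uses known chemistry and sets out from 1. The ester is hydrolysed in 1 M aqueous HCl at 60 °C to 5-aminolevulinic acid hydrochloride F1. After neutralisation with NaOH, recombinant porphobilinogen synthase (5-aminolevulinate dehydratase, E. coli HemB, Zn2+/Mg2+, DTT, Tris pH 8, 37 °C, Ar) performs the same Knorr-type condensation, and the product is crystallised at pH 5.5. This fallback comes back to the route at 5, so step 2 is not needed. The share of 4 that step 3 needs as nucleophile is then made from part of this 5: esterification (SOCl2, MeOH, −10 to 4 °C) gives the dimethyl ester 3, which closes to 4 on neutralisation (NaHCO3, MeOH, rt).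

Step 5 is the next most likely to fail. The 2+2 union joins two polyacidic dipyrromethanes, the nucleophile 7 is precious and cannot be used in large excess, and self-coupling of 8 leads on to uroporphyrinogen I. The fallback sets out from 8 and replaces the 2+2 union by a linear 3+1 assembly with the monomer lactam 4, which is cheap, less hindered and can be used in much larger excess. 8 is coupled with 4 (10 equiv) under the conditions of step 3 to give the tripyrrane lactam methyl ester F2. 2 M KOH (rt, 72 h, Ar) opens it to the aminomethyl tripyrrane hexa-acid F3. F3 is coupled with 4 (10 equiv) in the same way, and the fallback comes back to the route at 10.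

Step 3 is the third. Deamination of 5 may be too slow at pH 4.8, or self-condensation of 5 may win over capture by 4. The fallback sets out from 5 and gives up the chemical cross-coupling for enzymatic head-to-tail assembly. Hydroxymethylbilane synthase is run on 5 in Tris pH 8.5 containing 0.3 M NH4Cl, where ammonia rather than water captures the released azafulvene (the known amine interception of this enzyme). This gives the aminomethylbilane directly, purified by anion exchange in the cold at pH 9–10. The fallback comes back to the route at 11, bypassing steps 3 to 6, and makes no new compound (F0).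

**Further compounds**
F1 | step 1 | 5-aminolevulinic acid hydrochloride | NCC(=O)CCC(=O)O.Cl
F2 | step 5 | tripyrrane lactam methyl ester (10 without its free-α terminal ring D) | O=C(O)CCc1c[nH]c(Cc2[nH]c(Cc3[nH]c4CNC(=O)Cc4c3CCC(=O)OC)c(CC(=O)O)c2CCC(=O)O)c1CC(=O)O
F3 | step 5 | aminomethyl tripyrrane hexa-acid (head-to-tail trimer of 5) | O=C(O)CCc1c[nH]c(Cc2[nH]c(Cc3[nH]c(CN)c(CC(=O)O)c3CCC(=O)O)c(CC(=O)O)c2CCC(=O)O)c1CC(=O)O
F0 | step 3 | none | none
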